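The numbers in the tables stem from a simulated flask for an exercise, noise included.

- The grey run levels off near 76.6% of its X, and the bench rule "one G takes one X away from D" reads 75.0% there, from a ratio of G to X of 0.250.

| setting | amber | grey | summer | dawn | winter | autumn |
|---|---|---|---|---|---|---|
| X | 0.050 M | 0.20 M | 0.10 M | 0.10 M | 0.10 M | 0.10 M |
| Q | 0.40 M | 0.40 M | 0.400 M | 0.400 M | 0.400 M | 0.400 M |
| G | 0.050 M | 0.050 M | 0.0500 M | 0.0500 M | 0.0500 M | 0.0500 M |
| E | 5 mM | 5 mM | 5.00 mM | 5.00 mM | 5.00 mM | 5.00 mM |
| temperature | 45 °C | 72 °C | 95 °C | 80 °C | 50 °C | 65 °C |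
| remark | run made earlier | run made earlier |  |  |  |  |
| time |  |  | 6.0 d | 6.0 d | 6.0 d | 6.0 d |

| run | time / d | D / % |
|---|---|---|
| amber | 5.00 | 35.5 |
| amber | 10.0 | 38.3 |
| amber | 25.0 | 38.4 |
| amber | 60.0 | 36.9 |
| grey | 1.25 | 74.1 |
| grey | 2.50 | 75.9 |
| grey | 6.00 | 77.4 |
| grey | 15.0 | 76.4 |

(each reading ± 1 percentage point)



- the flask that comes out highest in amount of D, in percent of the X charged, or "all alike" when all lie within 1.5 percentage points (summer / dawn / winter / autumn / all alike)
- D at the end, in percent of the X charged, summer
- D at the end, in percent of the X charged, dawn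
- D at the end, in percent of the X charged, winter
- D at the end, in percent of the X charged, autumn

- The amber run marks the border: its ratio of G to X is 1.00, so the rule leaves no D, but the readings stand near 37.9%.
- If each missing X did take one G, the amber readings would mean 0.0311 M of X lost and 0.0189 M of G unspent, so the rule, which spends all of the G, does not describe the amber run.
- The four new flasks have a ratio of 0.500, between the two runs, so I go to logarithms. I suppose that X divides between Q and G, with the share going to G falling as G falls. As long as Q stays near its charge, equal portions of D then cut G by equal factors.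
- On this supposition the amber readings give 0.0449 M of D to cut G by a factor of 10, and the grey readings give 0.127 M. The grey figure rests on a reckoned remainder of 0.00313 M of G, which a scatter of 1 percentage point in the readings shakes.
- I let the logarithm of this amount grow evenly with temperature. That gives summer a decade of G, the amount of D formed while unspent G falls by a factor of 10, of 0.309 M. This is a selectivity factor written as a concentration. For winter the same step gives 0.0545 M.
- In my reckoning D is X charged less the G spent on X, and that G follows from D through the decade, so I substitute back and forth. My summer comes to 78.3% and my winter to 55.0%, so summer stands higher. Summer is the weaker figure, since 95 °C lies beyond both runs.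
- The forecast also picks summer, with 94% for summer, 88% for dawn, 71% for autumn and 45% for winter. Its grounds differ from mine: “This looks like an equilibrium rather than a yield limited by G”.
- Summer gives 71.1%, above dawn, autumn and winter, which give 65.0%, 60.0% and 53.9%.

    X + Q → D (k = 0.646 L mol⁻¹ h⁻¹, Ea = 80.0 kJ mol⁻¹)
    X + G → Z (k = 6.31 L mol⁻¹ h⁻¹, Ea = 57.0 kJ mol⁻¹)
    G → L (k = 0.0538 h⁻¹, Ea = 126 kJ mol⁻¹)
    G + E → J (k = 11.4 L mol⁻¹ h⁻¹, Ea = 58.0 kJ mol⁻¹)
    (constants at 80 °C)

- In summer, after 6.00 d, the X outside D stands as Z, 28.9% of the X charged. Summer's decade 0.309 M turns the D of summer into 20.6% of the X charged as missing X. In winter, whose temperature lies between those of the two runs, the decade 0.0545 M turns the D of winter into 44.9% against a Z of 43.4%.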